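**Plan**

1. The target is 5,7,2',4'-tetrahydroxy-6,8,3'-triprenylisoflavone. It is achiral, so no stereochemistry has to be set; the two stereocentres met on the way (a cycloadduct and a carbinol) are racemic and are erased.
2. Retrosynthesis: remove the O-silyl and O-methoxymethyl groups; cut ring C at O1–C2 and C2–C3 (C2 as a one-carbon unit); cut C3–C4 (benzyl Grignard plus aldehyde) and C4–C4a (formyl); cut ring A at C8–C8a and C6–C7.
3. Enabling feature: ring A alternates oxygen-bearing carbons (C5, C7, C8a) with carbon-bearing ones (C4a, C6, C8). This is the pattern that a 3-oxy vinylketene (from a 3-siloxycyclobutenone) and an oxygenated alkyne produce in a cyclobutenone–siloxyalkyne benzannulation.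
4. Forward: one prenylated siloxyalkyne is used twice (with ketene to give the cyclobutenone, then as the alkyne partner) → ring A phenol → formyl at C4a → ring B benzyl unit joined at C3–C4 → oxidation → ring C closed with a one-carbon unit → deprotection.
5. Ring B comes from resorcinol by two directed ortho-metalations (prenyl, then the CH2 unit).
6. Protecting groups: C5–O and C7–O are triisopropylsilyl ethers (fluoride), ring B carries methoxymethyl ethers (mild acid), and C8a–OH stays free for formylation and ring closure, so no ether dealkylation is needed beside the prenyl groups.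

Key step: step 4

Remark: ketene is taken from the pyrolysis of acetone in a standard ketene generator and led directly into the reaction flask; it is listed as an intermediate.

**Route**

Step 1
Reactants: 1 prenyl bromide (1-bromo-3-methylbut-2-ene); 2 ethynylmagnesium bromide (HC≡CMgBr)
Product: 3 5-methylhex-4-en-1-yne
Conditions: 2 (1.5 equiv), CuCl (5 mol%), THF, 0 °C → rt; fractional distillation
Reagents that add atoms: none
Why: CuCl-catalysed allylic substitution of the alkynyl Grignard reagent at the unhindered primary carbon of the prenyl halide (SN2 mode) is a standard entry to skipped 1,4-enynes, and the excess of 2 limits double alkylation.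

Step 2
Reactants: 3 5-methylhex-4-en-1-yne
Product: 6 triisopropyl[(5-methylhex-4-en-1-yn-1-yl)oxy]silane, via lithium acetylide 4 (not isolated), via lithium ynolate 5 (not isolated)
Conditions: n-BuLi, THF, −78 °C; t-BuOOLi (from t-BuOOH and LiN(SiMe3)2), −78 → 0 °C; i-Pr3SiOTf, −78 → 0 °C
Reagents that add atoms: tert-butyl hydroperoxide, CC(C)(C)OO; triisopropylsilyl trifluoromethanesulfonate, CC(C)[Si](C(C)C)(C(C)C)OS(=O)(=O)C(F)(F)F
Why: Oxidation of the lithium acetylide with lithium tert-butyl peroxide gives the lithium ynolate (known ynolate synthesis), and the bulky silyl triflate traps it on oxygen to give an isolable triisopropylsiloxyalkyne; only the far more acidic acetylenic C–H is deprotonated, so the skipped enyne should not isomerise.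

Step 3
Reactants: 6 triisopropyl[(5-methylhex-4-en-1-yn-1-yl)oxy]silane; 7 acetone (source of ketene)
Product: 9 2-(3-methylbut-2-en-1-yl)-3-[(triisopropylsilyl)oxy]cyclobut-2-en-1-one, via ketene 8 (not isolated)
Conditions: ketene gas (pyrolysis of 7, ketene lamp, excess) passed into 6, CH2Cl2, 0 °C → rt; rapid filtration through Et3N-deactivated silica
Reagents that add atoms: none
Why: Ketene adds to the electron-rich siloxyalkyne in a polar [2+2] cycloaddition (the alkyne carbon bearing the prenyl group attacks the ketene carbonyl carbon), the known route to 3-siloxycyclobutenones, and the unactivated prenyl alkene does not react with ketene itself.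

Step 4
Reactants: 9 2-(3-methylbut-2-en-1-yl)-3-[(triisopropylsilyl)oxy]cyclobut-2-en-1-one; 6 triisopropyl[(5-methylhex-4-en-1-yn-1-yl)oxy]silane
Product: 14 2,4-bis(3-methylbut-2-en-1-yl)-3,5-bis[(triisopropylsilyl)oxy]phenol, via vinylketene 10 (not isolated), via vinylcyclobutenone 11 (not isolated), via dienylketene 12 (not isolated), via cyclohexadienone 13 (not isolated)
Conditions: 6 (1.3 equiv), degassed toluene (0.5 M), sealed tube, 80 °C, then 110 °C
Reagents that add atoms: none
Why: Heating should open cyclobutenone 9 in a four-electron electrocyclic reaction to vinylketene 10, whose ketene C=C adds alkyne 6 in a [2+2] cycloaddition to give 4-vinylcyclobutenone 11; a second four-electron opening gives dienylketene 12, which closes by six-electron disrotatory electrocyclisation to dienone 13 and tautomerises to phenol 14. The closest known reaction is the Danheiser benzannulation of cyclobutenones with trialkylsiloxyalkynes, which gives resorcinol monosilyl ethers; here the 3-siloxy group of 9 supplies the third ring oxygen. Ring A is closed in the six-electron electrocyclisation, which re-forms the C4a–C8a bond after the cycloaddition has made the two new bonds C8–C8a and C6–C7. No stereocentre is set: the quaternary carbon of 11 is racemic and becomes trigonal on ring opening, and because the ring openings are reversible only the dienylketene geometry that can cyclise is consumed. The step needs regiocontrol in the cycloaddition and chemoselectivity against the prenyl alkenes: the alkyne carbon bearing the prenyl group is the nucleophilic carbon of the ynol ether and bonds to the ketene carbonyl carbon, which places that prenyl ortho to the new hydroxyl, while the isolated trisubstituted alkenes are far less nucleophilic than the ynol ether and their one-carbon tether is too short for an intramolecular ketene–alkene cycloaddition.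

Step 5
Reactants: 14 2,4-bis(3-methylbut-2-en-1-yl)-3,5-bis[(triisopropylsilyl)oxy]phenol
Product: 16 2-hydroxy-3,5-bis(3-methylbut-2-en-1-yl)-4,6-bis[(triisopropylsilyl)oxy]benzaldehyde, via hydroxymethylphenol 15 (not isolated)
Conditions: MgCl2, Et3N, (CH2O)n, MeCN, reflux; cold aq NH4Cl
Reagents that add atoms: paraformaldehyde (as formaldehyde), C=O
Why: In the magnesium-mediated ortho-formylation (Casnati–Skattebøl) the magnesium phenoxide delivers formaldehyde to the only ring C–H, which is ortho to the free hydroxyl, and a second formaldehyde oxidises the benzylic alkoxide 15 by hydride transfer; aryl silyl ethers and prenyl groups should be untouched.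

Step 6
Reactants: 17 resorcinol
Product: 18 1,3-bis(methoxymethoxy)benzene
Conditions: MOMCl (2.5 equiv), i-Pr2NEt, CH2Cl2, 0 °C → rt
Reagents that add atoms: chloromethyl methyl ether, COCCl
Why: Standard O-alkylation of both phenols; the methoxymethyl ethers later serve as directors for ortho-metalation.

Step 7
Reactants: 18 1,3-bis(methoxymethoxy)benzene; 1 prenyl bromide
Product: 20 1,3-bis(methoxymethoxy)-2-(3-methylbut-2-en-1-yl)benzene, via aryllithium 19 (not isolated)
Conditions: n-BuLi, THF, 0 °C → rt; CuBr·SMe2 (20 mol%), −78 °C; 1, −78 °C → rt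
Reagents that add atoms: none
Why: Directed ortho-metalation at the position flanked by both methoxymethoxy groups, followed by CuBr-mediated SN2 allylation with prenyl bromide, is a well-used route to 2-prenylresorcinol ethers.

Step 8
Reactants: 20 1,3-bis(methoxymethoxy)-2-(3-methylbut-2-en-1-yl)benzene
Product: 22 [2,4-bis(methoxymethoxy)-3-(3-methylbut-2-en-1-yl)phenyl]methanol, via aryllithium 21 (not isolated)
Conditions: n-BuLi, TMEDA, THF, −20 → 0 °C; dry (CH2O)n, 0 °C → rt; aq NH4Cl
Reagents that add atoms: paraformaldehyde (as formaldehyde), C=O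
Why: A second directed ortho-metalation takes place at one of the two equivalent positions next to a methoxymethoxy group, and the aryllithium is hydroxymethylated by formaldehyde.

Step 9
Reactants: 22 [2,4-bis(methoxymethoxy)-3-(3-methylbut-2-en-1-yl)phenyl]methanol
Product: 23 1-(chloromethyl)-2,4-bis(methoxymethoxy)-3-(3-methylbut-2-en-1-yl)benzene
Conditions: Ph3P and N-chlorosuccinimide (premixed), THF, 0 °C → rt; used without chromatography
Reagents that add atoms: N-chlorosuccinimide, O=C1CCC(=O)N1Cl
Why: Appel-type chlorination through the alkoxyphosphonium salt runs under neutral conditions, so the acid-labile acetals and the prenyl group should survive and the reactive electron-rich benzylic chloride is never exposed to acid.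

Step 10
Reactants: 16 2-hydroxy-3,5-bis(3-methylbut-2-en-1-yl)-4,6-bis[(triisopropylsilyl)oxy]benzaldehyde; 23 1-(chloromethyl)-2,4-bis(methoxymethoxy)-3-(3-methylbut-2-en-1-yl)benzene
Product: 25 racemic 1-{2-hydroxy-3,5-bis(3-methylbut-2-en-1-yl)-4,6-bis[(triisopropylsilyl)oxy]phenyl}-2-[2,4-bis(methoxymethoxy)-3-(3-methylbut-2-en-1-yl)phenyl]ethan-1-ol, via benzylmagnesium chloride 24 (not isolated)
Conditions: 23, Mg, THF, 0 °C (slow addition); 16, t-BuMgCl (1.0 equiv), THF, −78 °C, then 24 (1.5 equiv), −78 → −20 °C; aq NH4Cl at −20 °C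
Reagents that add atoms: none
Why: Grignard addition of the benzylmagnesium chloride to the aldehyde of the preformed magnesium phenoxide forms the C3–C4 bond; the new carbinol stereocentre arises as a racemate and is removed by the oxidation in step 11, and the all-magnesium, low-temperature protocol is chosen to keep the neighbouring aryl silyl ether from migrating to the alkoxide.

Step 11
Reactants: 25 racemic carbinol from step 10
Product: 26 1-{2-hydroxy-3,5-bis(3-methylbut-2-en-1-yl)-4,6-bis[(triisopropylsilyl)oxy]phenyl}-2-[2,4-bis(methoxymethoxy)-3-(3-methylbut-2-en-1-yl)phenyl]ethan-1-one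
Conditions: Dess–Martin periodinane, NaHCO3, CH2Cl2, 0 °C → rt
Reagents that add atoms: none
Why: Dess–Martin oxidation of the secondary benzylic alcohol should give the hydrogen-bonded ortho-hydroxy ketone under buffered, non-acidic conditions compatible with silyl ethers, acetals and alkenes; the fully substituted phenol has no free ring position for over-oxidation.

Step 12
Reactants: 26 deoxybenzoin from step 11
Product: 28 3-[2,4-bis(methoxymethoxy)-3-(3-methylbut-2-en-1-yl)phenyl]-6,8-bis(3-methylbut-2-en-1-yl)-5,7-bis[(triisopropylsilyl)oxy]-4H-chromen-4-one, via enaminone 27 (not isolated)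
Conditions: Me2NCH(OMe)2 (3 equiv), toluene, 90 °C
Reagents that add atoms: N,N-dimethylformamide dimethyl acetal, COC(OC)N(C)C
Why: This is the classical deoxybenzoin route to isoflavones: the amide acetal condenses at the doubly activated methylene to enaminone 27, and addition of the free phenol to the enamine carbon with loss of dimethylamine (6-endo addition–elimination) closes the pyranone ring C.

Step 13
Reactants: 28 protected isoflavone from step 12
Product: 29 3-[2,4-dihydroxy-3-(3-methylbut-2-en-1-yl)phenyl]-6,8-bis(3-methylbut-2-en-1-yl)-5,7-bis[(triisopropylsilyl)oxy]-4H-chromen-4-one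
Conditions: 3 M aq HCl, MeOH–THF, 40 °C
Reagents that add atoms: none
Why: Acid-catalysed transacetalisation in methanol removes both methoxymethyl groups under conditions commonly used on prenylated flavonoids, while the ring A prenyl groups remain flanked by silyl ethers and so cannot cyclise onto a free phenol.

Step 14
Reactants: 29 bis-silyl isoflavone from step 13
Product: 30 Euchrenone b2 (5,7-dihydroxy-3-[2,4-dihydroxy-3-(3-methylbut-2-en-1-yl)phenyl]-6,8-bis(3-methylbut-2-en-1-yl)-4H-chromen-4-one)
Conditions: Bu4NF, AcOH (1:1), THF, 0 °C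
Reagents that add atoms: none
Why: Fluoride cleaves both aryl silyl ethers rapidly at 0 °C, and the acetic acid buffer keeps the polyphenolic isoflavone from standing as a basic phenoxide.

**Compound list**

1 | prenyl bromide (1-bromo-3-methylbut-2-ene) | CC(C)=CCBr | starting material
2 | ethynylmagnesium bromide | C#C[Mg]Br | starting material
3 | 5-methylhex-4-en-1-yne | C#CCC=C(C)C | intermediate
4 | lithium 5-methylhex-4-en-1-yn-1-ide | [Li]C#CCC=C(C)C | intermediate
5 | lithium 5-methylhex-4-en-1-yn-1-olate | [Li]OC#CCC=C(C)C | intermediate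
6 | triisopropyl[(5-methylhex-4-en-1-yn-1-yl)oxy]silane | CC(C)=CCC#CO[Si](C(C)C)(C(C)C)C(C)C | intermediate
7 | acetone | CC(C)=O | starting material
8 | ketene | C=C=O | intermediate
9 | 2-(3-methylbut-2-en-1-yl)-3-[(triisopropylsilyl)oxy]cyclobut-2-en-1-one | CC(C)=CCC1=C(O[Si](C(C)C)(C(C)C)C(C)C)CC1=O | intermediate
10 | 2-(3-methylbut-2-en-1-yl)-3-[(triisopropylsilyl)oxy]buta-1,3-dien-1-one (vinylketene) | CC(C)=CCC(=C=O)C(=C)O[Si](C(C)C)(C(C)C)C(C)C | intermediate
11 | racemic 2,4-bis(3-methylbut-2-en-1-yl)-3-[(triisopropylsilyl)oxy]-4-{1-[(triisopropylsilyl)oxy]ethenyl}cyclobut-2-en-1-one | CC(C)=CCC1=C(O[Si](C(C)C)(C(C)C)C(C)C)C(CC=C(C)C)(C(=C)O[Si](C(C)C)(C(C)C)C(C)C)C1=O | intermediate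
12 | 2,4-bis(3-methylbut-2-en-1-yl)-3,5-bis[(triisopropylsilyl)oxy]hexa-1,3,5-trien-1-one, C3=C4 isomer with C2 and C5 cis | O=C=C(CC=C(C)C)/C(O[Si](C(C)C)(C(C)C)C(C)C)=C(CC=C(C)C)\C(=C)O[Si](C(C)C)(C(C)C)C(C)C | intermediate
13 | 2,4-bis(3-methylbut-2-en-1-yl)-3,5-bis[(triisopropylsilyl)oxy]cyclohexa-2,4-dien-1-one | O=C1CC(O[Si](C(C)C)(C(C)C)C(C)C)=C(CC=C(C)C)C(O[Si](C(C)C)(C(C)C)C(C)C)=C1CC=C(C)C | intermediate
14 | 2,4-bis(3-methylbut-2-en-1-yl)-3,5-bis[(triisopropylsilyl)oxy]phenol | Oc1cc(O[Si](C(C)C)(C(C)C)C(C)C)c(CC=C(C)C)c(O[Si](C(C)C)(C(C)C)C(C)C)c1CC=C(C)C | intermediate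
15 | 2-(hydroxymethyl)-4,6-bis(3-methylbut-2-en-1-yl)-3,5-bis[(triisopropylsilyl)oxy]phenol (present as its magnesium salt) | OCc1c(O)c(CC=C(C)C)c(O[Si](C(C)C)(C(C)C)C(C)C)c(CC=C(C)C)c1O[Si](C(C)C)(C(C)C)C(C)C | intermediate
16 | 2-hydroxy-3,5-bis(3-methylbut-2-en-1-yl)-4,6-bis[(triisopropylsilyl)oxy]benzaldehyde | O=Cc1c(O)c(CC=C(C)C)c(O[Si](C(C)C)(C(C)C)C(C)C)c(CC=C(C)C)c1O[Si](C(C)C)(C(C)C)C(C)C | intermediate
17 | resorcinol | Oc1cccc(O)c1 | starting material
18 | 1,3-bis(methoxymethoxy)benzene | COCOc1cccc(OCOC)c1 | intermediate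
19 | [2,6-bis(methoxymethoxy)phenyl]lithium | [Li]c1c(OCOC)cccc1OCOC | intermediate
20 | 1,3-bis(methoxymethoxy)-2-(3-methylbut-2-en-1-yl)benzene | COCOc1cccc(OCOC)c1CC=C(C)C | intermediate
21 | [2,4-bis(methoxymethoxy)-3-(3-methylbut-2-en-1-yl)phenyl]lithium | [Li]c1ccc(OCOC)c(CC=C(C)C)c1OCOC | intermediate
22 | [2,4-bis(methoxymethoxy)-3-(3-methylbut-2-en-1-yl)phenyl]methanol | OCc1ccc(OCOC)c(CC=C(C)C)c1OCOC | intermediate
23 | 1-(chloromethyl)-2,4-bis(methoxymethoxy)-3-(3-methylbut-2-en-1-yl)benzene | ClCc1ccc(OCOC)c(CC=C(C)C)c1OCOC | intermediate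
24 | [2,4-bis(methoxymethoxy)-3-(3-methylbut-2-en-1-yl)benzyl]magnesium chloride | Cl[Mg]Cc1ccc(OCOC)c(CC=C(C)C)c1OCOC | intermediate
25 | racemic 1-{2-hydroxy-3,5-bis(3-methylbut-2-en-1-yl)-4,6-bis[(triisopropylsilyl)oxy]phenyl}-2-[2,4-bis(methoxymethoxy)-3-(3-methylbut-2-en-1-yl)phenyl]ethan-1-ol | OC(Cc1ccc(OCOC)c(CC=C(C)C)c1OCOC)c1c(O)c(CC=C(C)C)c(O[Si](C(C)C)(C(C)C)C(C)C)c(CC=C(C)C)c1O[Si](C(C)C)(C(C)C)C(C)C | intermediate
26 | 1-{2-hydroxy-3,5-bis(3-methylbut-2-en-1-yl)-4,6-bis[(triisopropylsilyl)oxy]phenyl}-2-[2,4-bis(methoxymethoxy)-3-(3-methylbut-2-en-1-yl)phenyl]ethan-1-one | O=C(Cc1ccc(OCOC)c(CC=C(C)C)c1OCOC)c1c(O)c(CC=C(C)C)c(O[Si](C(C)C)(C(C)C)C(C)C)c(CC=C(C)C)c1O[Si](C(C)C)(C(C)C)C(C)C | intermediate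
27 | 3-(dimethylamino)-1-{2-hydroxy-3,5-bis(3-methylbut-2-en-1-yl)-4,6-bis[(triisopropylsilyl)oxy]phenyl}-2-[2,4-bis(methoxymethoxy)-3-(3-methylbut-2-en-1-yl)phenyl]prop-2-en-1-one (alkene geometry of no consequence) | CN(C)C=C(C(=O)c1c(O)c(CC=C(C)C)c(O[Si](C(C)C)(C(C)C)C(C)C)c(CC=C(C)C)c1O[Si](C(C)C)(C(C)C)C(C)C)c1ccc(OCOC)c(CC=C(C)C)c1OCOC | intermediate
28 | 3-[2,4-bis(methoxymethoxy)-3-(3-methylbut-2-en-1-yl)phenyl]-6,8-bis(3-methylbut-2-en-1-yl)-5,7-bis[(triisopropylsilyl)oxy]-4H-chromen-4-one | CC(C)=CCc1c(OCOC)ccc(-c2coc3c(CC=C(C)C)c(O[Si](C(C)C)(C(C)C)C(C)C)c(CC=C(C)C)c(O[Si](C(C)C)(C(C)C)C(C)C)c3c2=O)c1OCOC | intermediate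
29 | 3-[2,4-dihydroxy-3-(3-methylbut-2-en-1-yl)phenyl]-6,8-bis(3-methylbut-2-en-1-yl)-5,7-bis[(triisopropylsilyl)oxy]-4H-chromen-4-one | CC(C)=CCc1c(O)ccc(-c2coc3c(CC=C(C)C)c(O[Si](C(C)C)(C(C)C)C(C)C)c(CC=C(C)C)c(O[Si](C(C)C)(C(C)C)C(C)C)c3c2=O)c1O | intermediate
30 | Euchrenone b2 | CC(C)=CCc1c(O)ccc(-c2coc3c(CC=C(C)C)c(O)c(CC=C(C)C)c(O)c3c2=O)c1O | target

**Step count and risks**

Total step count: 14. Longest linear sequence: 10 steps (steps 1, 2, 3, 4, 5, 10, 11, 12, 13, 14); the ring B branch (steps 6–9) joins at step 10.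

Steps most likely to fail:

1. Step 4 (benzannulation). The ring opening of the vinylogous silyl ester 9 may be slow relative to silyl transfer from 9 to the product phenol, and the vinylketene may dimerise or acylate the product phenol. Fallback: ring A is taken from the aromatic pool instead of being built. Commercial 2,4,6-trihydroxybenzaldehyde F1 would be C-prenylated twice with prenyl bromide 1 (aq KOH, 0 °C) to 2,4,6-trihydroxy-3,5-bis(3-methylbut-2-en-1-yl)benzaldehyde F2. Silylation with i-Pr3SiOTf (2 equiv) and 2,6-lutidine should then cap the 4-hydroxyl and one of the two equivalent chelated ortho hydroxyls. The fallback sets out from 1 and returns to the route at aldehyde 16.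

2. Step 10 (benzyl Grignard addition). Magnesium insertion into the electron-rich benzylic chloride may be overtaken by Wurtz homocoupling or ionisation of the chloride, and after addition the neighbouring silyl group may migrate to the new alkoxide. Fallback: the polarity is reversed so that ring A is the carbon nucleophile. Aryllithium 21 (from 20) would be opened with ethylene oxide to 2-[2,4-bis(methoxymethoxy)-3-(3-methylbut-2-en-1-yl)phenyl]ethan-1-ol F3, and Dess–Martin oxidation would give 2-[2,4-bis(methoxymethoxy)-3-(3-methylbut-2-en-1-yl)phenyl]acetaldehyde F4. Phenol 14 would be converted with EtMgBr into its bromomagnesium phenoxide F5, which in toluene should add F4 at its only free ortho carbon (magnesium phenoxide ortho-hydroxyalkylation). The fallback sets out from 20 and 14, bypasses steps 5, 8 and 9, and returns at carbinol 25.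

3. Step 3 (ketene cycloaddition). The siloxyalkyne may oligomerise under the ketene stream, and the vinylogous silyl ester may hydrolyse during isolation. Fallback: the cyclobutenone oxygen is silylated last instead of being carried through the cycloaddition. Commercial ethoxyacetylene F6 would be lithiated (n-BuLi, THF–DMPU) to lithium ethoxyacetylide F7 and alkylated with prenyl bromide 1 to 1-ethoxy-5-methylhex-4-en-1-yne F8. Ketene 8 should add to give the robust 3-ethoxy-2-(3-methylbut-2-en-1-yl)cyclobut-2-en-1-one F9. Dilute aqueous HCl would hydrolyse it to 3-hydroxy-2-(3-methylbut-2-en-1-yl)cyclobut-2-en-1-one F10 (the enol of the 1,3-dione), and i-Pr3SiCl/Et3N would silylate this immediately before use. The fallback sets out from 1 and returns at cyclobutenone 9.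

**Further compounds**

F1 | step 4 | 2,4,6-trihydroxybenzaldehyde | O=Cc1c(O)cc(O)cc1O
F2 | step 4 | 2,4,6-trihydroxy-3,5-bis(3-methylbut-2-en-1-yl)benzaldehyde | O=Cc1c(O)c(CC=C(C)C)c(O)c(CC=C(C)C)c1O
F3 | step 10 | 2-[2,4-bis(methoxymethoxy)-3-(3-methylbut-2-en-1-yl)phenyl]ethan-1-ol | OCCc1ccc(OCOC)c(CC=C(C)C)c1OCOC
F4 | step 10 | 2-[2,4-bis(methoxymethoxy)-3-(3-methylbut-2-en-1-yl)phenyl]acetaldehyde | O=CCc1ccc(OCOC)c(CC=C(C)C)c1OCOC
F5 | step 10 | bromomagnesium 2,4-bis(3-methylbut-2-en-1-yl)-3,5-bis[(triisopropylsilyl)oxy]phenoxide | Br[Mg]Oc1cc(O[Si](C(C)C)(C(C)C)C(C)C)c(CC=C(C)C)c(O[Si](C(C)C)(C(C)C)C(C)C)c1CC=C(C)C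
F6 | step 3 | ethoxyacetylene | CCOC#C
F7 | step 3 | lithium ethoxyacetylide | CCOC#C[Li]
F8 | step 3 | 1-ethoxy-5-methylhex-4-en-1-yne | CCOC#CCC=C(C)C
F9 | step 3 | 3-ethoxy-2-(3-methylbut-2-en-1-yl)cyclobut-2-en-1-one | CCOC1=C(CC=C(C)C)C(=O)C1
F10 | step 3 | 3-hydroxy-2-(3-methylbut-2-en-1-yl)cyclobut-2-en-1-one | OC1=C(CC=C(C)C)C(=O)C1
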